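The target is read as the 1,5 O→C acyl-shift isomer of a ferulate ester. Numbering the heptanoid chain from the carbinol carbon C1 (bearing the 4-hydroxyphenyl ring), the C1 oxygen is 1,5-related to C5, so the δ-hydroxy-β-diketone is disconnected at C4–C5 with that oxygen as carrier of the feruloyl group. One aliphatic Baker–Venkataraman rearrangement forges the unsymmetrical diketone regiospecifically, frees the benzylic alcohol without breaking its C–O bond and stores the dehydration-prone product as a diketonate. The precursor is the ester of O-silyl ferulic acid with an (S)-4-aryl-4-hydroxybutan-2-one, whose stereocentre comes from copper-catalysed conjugate borylation–oxidation of 4-hydroxybenzalacetone, not from an aldol.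

Key step: step 5

Remark: the C4=C5 enol geometry written in the SMILES is one tautomeric depiction. β-Diketone enols interconvert through the diketo form, so only C1 (S) and the C6=C7 (E) alkene are configurational, and the route delivers the tautomeric equilibrium of the one compound.

Step 1
Reactants: 1 (E)-4-(4-hydroxyphenyl)but-3-en-2-one
Product: 2 (E)-4-[4-(triisopropylsilyloxy)phenyl]but-3-en-2-one
Conditions: TIPSCl (1.2 equiv), imidazole (2.5 equiv), DMF, 0 °C to rt
Reagents that add atoms: chlorotriisopropylsilane, CC(C)[Si](Cl)(C(C)C)C(C)C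
Why: Phenol silylation with a silyl chloride and imidazole is routine, and the bulky TIPS ether should survive the alkoxide, perborate, carbodiimide and lithium amide steps yet leave with fluoride.

Step 2
Reactants: 2 (E)-4-[4-(triisopropylsilyloxy)phenyl]but-3-en-2-one
Product: 4 (S)-4-hydroxy-4-[4-(triisopropylsilyloxy)phenyl]butan-2-one, via β-boryl ketone 3 (not isolated)
Conditions: B2pin2 (1.1 equiv), CuCl (3 mol%), NaOtBu (4 mol%), (R,S)-Josiphos [(R)-1-[(S)-2-(diphenylphosphino)ferrocenyl]ethyldicyclohexylphosphine] (3 mol%), MeOH (2 equiv), THF, rt; then NaBO3·4H2O (4 equiv), THF/H2O, 0 °C to rt, same pot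
Reagents that add atoms: sodium perborate, [Na+].[Na+].O[B-]1(O)OO[B-](O)(O)OO1 (hydroxyl oxygen of 4); bis(pinacolato)diboron, CC1(C)OB(OC1(C)C)B1OC(C)(C)C(C)(C)O1 (Bpin group of 3 only)
Why: Copper(I)-catalysed enantioselective conjugate borylation of an acyclic β-aryl enone followed by stereoretentive perborate oxidation of the C–B bond amounts to a formal asymmetric hydration, in which the ferrocenyl bisphosphine on the Cu–Bpin species must direct boron to the Si face of the β-carbon to fix (S) at the carbinol (the mirror-image ligand is used if a first run shows Re-face delivery).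

Step 3
Reactants: 5 (E)-ferulic acid
Product: 8 (E)-3-[3-methoxy-4-(triisopropylsilyloxy)phenyl]prop-2-enoic acid, via bis-silylated ferulate 6 (not isolated), via potassium carboxylate 7 (not isolated)
Conditions: TIPSCl (2.3 equiv), imidazole (5 equiv), DMF, rt; then K2CO3 (1.5 equiv), MeOH/THF/H2O, 0 °C to rt; then 1 M HCl to pH 3–4, 0 °C
Reagents that add atoms: chlorotriisopropylsilane, CC(C)[Si](Cl)(C(C)C)C(C)C
Why: Exhaustive silylation followed by selective carbonate-mediated solvolysis of the far more labile silyl ester is the standard access to an O-silyl hydroxycinnamic acid, the aryl TIPS ether being inert to mild aqueous base and brief cold acid.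

Step 4
Reactants: 4 (S)-4-hydroxy-4-[4-(triisopropylsilyloxy)phenyl]butan-2-one; 8 (E)-3-[3-methoxy-4-(triisopropylsilyloxy)phenyl]prop-2-enoic acid
Product: 9 (1S)-3-oxo-1-[4-(triisopropylsilyloxy)phenyl]butyl (E)-3-[3-methoxy-4-(triisopropylsilyloxy)phenyl]prop-2-enoate
Conditions: DCC (1.3 equiv), DMAP (0.1 equiv), CH2Cl2, 0 °C to rt
Reagents that add atoms: none
Why: Steglich esterification (carbodiimide activation, DMAP acyl transfer) acylates the secondary benzylic alcohol at oxygen without breaking the C1–O bond, so (S) is retained, and low temperature with only catalytic DMAP should hold back E1cB loss of the new acyloxy group.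

Step 5
Reactants: 9 (1S)-3-oxo-1-[4-(triisopropylsilyloxy)phenyl]butyl (E)-3-[3-methoxy-4-(triisopropylsilyloxy)phenyl]prop-2-enoate
Product: 12 (1S,6E)-1,5-dihydroxy-7-[3-methoxy-4-(triisopropylsilyloxy)phenyl]-1-[4-(triisopropylsilyloxy)phenyl]hepta-4,6-dien-3-one, via lithium enolate 10 (not isolated), via dilithium diketonate 11 (not isolated)
Conditions: LiHMDS (2.2 equiv), THF, −78 °C (9 added to the base), then to −20 °C; AcOH (2.5 equiv) in THF, −78 °C, then pH 7 phosphate buffer
Reagents that add atoms: none
Why: LiHMDS at −78 °C removes a proton from the unhindered methyl group to give the terminal lithium enolate 10, whose carbon adds to the ferulate carbonyl, and the six-membered tetrahedral intermediate then expels the C1 alkoxide, a 1,5 O→C acyl shift that forms the C4–C5 bond; the second equivalent of base converts the new β-diketone into the chelated diketonate 11, which drives the sequence and holds the product until the quench. The closest known reaction type is the Baker–Venkataraman rearrangement in its aliphatic form (β-acyloxy ketone to δ-hydroxy-β-diketone), which is also established for cinnamoyl esters. No ring remains in the product, the only cyclisation being the transient 6-exo-trig closure to the tetrahedral intermediate. No stereocentre is created, and because only the acyl–oxygen bond is cleaved the (S) configuration at C1 set in step 2 is carried through unchanged. The step needs methyl over methylene enolisation (the internal enolate would expel ferulate by E1cB) and carbonyl over conjugate attack on the cinnamate: the first is secured by kinetic deprotonation with a bulky amide at low temperature with the ester added to the base, the second by ring size (six-membered for 1,2-attack against eight for 1,4-attack). As the diketonate the product is also shielded from retro-aldol cleavage and from dehydration to the curcuminoid.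

Step 6
Reactants: 12 (1S,6E)-1,5-dihydroxy-7-[3-methoxy-4-(triisopropylsilyloxy)phenyl]-1-[4-(triisopropylsilyloxy)phenyl]hepta-4,6-dien-3-one
Product: 13 (1S,6E)-1,5-dihydroxy-7-(4-hydroxy-3-methoxyphenyl)-1-(4-hydroxyphenyl)hepta-4,6-dien-3-one
Conditions: TBAF (2.5 equiv), AcOH (3 equiv), THF, 0 °C; pH 7 phosphate buffer work-up
Reagents that add atoms: none
Why: Fluoride cleavage of aryl silyl ethers (phenoxide is a good leaving group on silicon) under acetic acid buffering should keep the medium near neutral, so that the δ-hydroxy-β-diketone neither dehydrates nor cyclises and the p-hydroxybenzylic carbinol does not ionise to a quinone methide, leaving C1 untouched.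

Compound list
1 | (E)-4-(4-hydroxyphenyl)but-3-en-2-one (4-hydroxybenzalacetone) | CC(=O)/C=C/c1ccc(O)cc1 | starting material
2 | (E)-4-[4-(triisopropylsilyloxy)phenyl]but-3-en-2-one | CC(=O)/C=C/c1ccc(O[Si](C(C)C)(C(C)C)C(C)C)cc1 | intermediate
3 | (S)-4-(4,4,5,5-tetramethyl-1,3,2-dioxaborolan-2-yl)-4-[4-(triisopropylsilyloxy)phenyl]butan-2-one | CC(=O)C[C@H](B1OC(C)(C)C(C)(C)O1)c1ccc(O[Si](C(C)C)(C(C)C)C(C)C)cc1 | intermediate
4 | (S)-4-hydroxy-4-[4-(triisopropylsilyloxy)phenyl]butan-2-one | CC(=O)C[C@H](O)c1ccc(O[Si](C(C)C)(C(C)C)C(C)C)cc1 | intermediate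
5 | (E)-ferulic acid, (E)-3-(4-hydroxy-3-methoxyphenyl)prop-2-enoic acid | COc1cc(/C=C/C(=O)O)ccc1O | starting material
6 | triisopropylsilyl (E)-3-[3-methoxy-4-(triisopropylsilyloxy)phenyl]prop-2-enoate | COc1cc(/C=C/C(=O)O[Si](C(C)C)(C(C)C)C(C)C)ccc1O[Si](C(C)C)(C(C)C)C(C)C | intermediate
7 | potassium (E)-3-[3-methoxy-4-(triisopropylsilyloxy)phenyl]prop-2-enoate | COc1cc(/C=C/C(=O)[O-])ccc1O[Si](C(C)C)(C(C)C)C(C)C.[K+] | intermediate
8 | (E)-3-[3-methoxy-4-(triisopropylsilyloxy)phenyl]prop-2-enoic acid | COc1cc(/C=C/C(=O)O)ccc1O[Si](C(C)C)(C(C)C)C(C)C | intermediate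
9 | (1S)-3-oxo-1-[4-(triisopropylsilyloxy)phenyl]butyl (E)-3-[3-methoxy-4-(triisopropylsilyloxy)phenyl]prop-2-enoate | CC(=O)C[C@H](OC(=O)/C=C/c1ccc(O[Si](C(C)C)(C(C)C)C(C)C)c(OC)c1)c1ccc(O[Si](C(C)C)(C(C)C)C(C)C)cc1 | intermediate
10 | lithium (4S)-4-{(E)-3-[3-methoxy-4-(triisopropylsilyloxy)phenyl]prop-2-enoyloxy}-4-[4-(triisopropylsilyloxy)phenyl]but-1-en-2-olate | [Li+].C=C([O-])C[C@H](OC(=O)/C=C/c1ccc(O[Si](C(C)C)(C(C)C)C(C)C)c(OC)c1)c1ccc(O[Si](C(C)C)(C(C)C)C(C)C)cc1 | intermediate
11 | dilithium salt (C1 alkoxide and chelated C3/C5 diketonate) of compound 12 | [Li+].[Li+].COc1cc(/C=C/C([O-])=C/C(=O)C[C@H]([O-])c2ccc(O[Si](C(C)C)(C(C)C)C(C)C)cc2)ccc1O[Si](C(C)C)(C(C)C)C(C)C | intermediate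
12 | (1S,6E)-1,5-dihydroxy-7-[3-methoxy-4-(triisopropylsilyloxy)phenyl]-1-[4-(triisopropylsilyloxy)phenyl]hepta-4,6-dien-3-one | COc1cc(/C=C/C(O)=C\C(=O)C[C@H](O)c2ccc(O[Si](C(C)C)(C(C)C)C(C)C)cc2)ccc1O[Si](C(C)C)(C(C)C)C(C)C | intermediate
13 | (1S,6E)-1,5-dihydroxy-7-(4-hydroxy-3-methoxyphenyl)-1-(4-hydroxyphenyl)hepta-4,6-dien-3-one (CNP0206527.1) | COc1cc(/C=C/C(O)=C\C(=O)C[C@H](O)c2ccc(O)cc2)ccc1O | target

Total step count: 6
Longest linear sequence: 5 steps (steps 1, 2, 4, 5, 6); step 3 prepares the acid 8 separately.

Steps most likely to fail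

Step 5. Enolisation may occur at the internal C2 methylene, or the enolates may equilibrate, after which E1cB expulsion of the ferulate returns enone 2 and acid 8; the acyl transfer may also stall. The fallback replaces the intramolecular shift by an intermolecular Claisen acylation with the carbinol capped. It sets out from 4, which is silylated (TESCl, imidazole, CH2Cl2) to (S)-4-(triethylsilyloxy)-4-[4-(triisopropylsilyloxy)phenyl]butan-2-one F1. Acid 8 is converted under neutral conditions (1-chloro-N,N,2-trimethylpropenylamine, CH2Cl2) into (E)-3-[3-methoxy-4-(triisopropylsilyloxy)phenyl]prop-2-enoyl chloride F2. The kinetic lithium enolate of F1 (LiHMDS, 2.1 equiv, THF, −78 °C) is C-acylated by F2 to give (1S,6E)-5-hydroxy-7-[3-methoxy-4-(triisopropylsilyloxy)phenyl]-1-(triethylsilyloxy)-1-[4-(triisopropylsilyloxy)phenyl]hepta-4,6-dien-3-one F3. Global desilylation (TBAF/AcOH, THF, 0 °C to rt) comes back to the route at 13.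

Step 4. The doubly activated (benzylic, β-keto) ester may undergo base-promoted β-elimination as soon as it forms, or acylation of the hindered carbinol may be slow and diverted to N-acylurea. The fallback avoids an isolated ester by acylating the aldolate–enolate dianion. It sets out from 4, which with LiHMDS (3.1 equiv, THF, −78 °C) should give dilithium (S)-4-oxido-4-[4-(triisopropylsilyloxy)phenyl]but-1-en-2-olate F4. To this is added 1-[(E)-3-[3-methoxy-4-(triisopropylsilyloxy)phenyl]prop-2-enoyl]-1H-benzotriazole F5, prepared from 8 (1H-benzotriazole, DCC, CH2Cl2). C-acylation at the terminal enolate carbon, or O-acylation at the alkoxide followed by the same 1,5-shift within the preformed enolate, converge on 11. The buffered quench of step 5 then comes back to the route at 12.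

Step 2. Facial discrimination on the electron-rich enone may be poor, and the β-hydroxy ketone may suffer retro-aldol cleavage, dehydration or partial desilylation during the basic oxidative work-up. The fallback delivers the oxygen as an epoxide instead of through boron. It sets out from 2, which on Juliá–Colonna epoxidation (poly-D-leucine, urea–H2O2, DBU, THF) should give (3S,4R)-3,4-epoxy-4-[4-(triisopropylsilyloxy)phenyl]butan-2-one F6. SmI2 (THF/MeOH, −90 °C) then cleaves the Cα–O bond reductively with the benzylic C–O bond intact and comes back to the route at 4.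

Further compounds
F1 | step 5 | (S)-4-(triethylsilyloxy)-4-[4-(triisopropylsilyloxy)phenyl]butan-2-one | CC(=O)C[C@H](O[Si](CC)(CC)CC)c1ccc(O[Si](C(C)C)(C(C)C)C(C)C)cc1
F2 | step 5 | (E)-3-[3-methoxy-4-(triisopropylsilyloxy)phenyl]prop-2-enoyl chloride | COc1cc(/C=C/C(=O)Cl)ccc1O[Si](C(C)C)(C(C)C)C(C)C
F3 | step 5 | (1S,6E)-5-hydroxy-7-[3-methoxy-4-(triisopropylsilyloxy)phenyl]-1-(triethylsilyloxy)-1-[4-(triisopropylsilyloxy)phenyl]hepta-4,6-dien-3-one | COc1cc(/C=C/C(O)=C\C(=O)C[C@H](O[Si](CC)(CC)CC)c2ccc(O[Si](C(C)C)(C(C)C)C(C)C)cc2)ccc1O[Si](C(C)C)(C(C)C)C(C)C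
F4 | step 4 | dilithium (S)-4-oxido-4-[4-(triisopropylsilyloxy)phenyl]but-1-en-2-olate | [Li+].[Li+].C=C([O-])C[C@H]([O-])c1ccc(O[Si](C(C)C)(C(C)C)C(C)C)cc1
F5 | step 4 | 1-[(E)-3-[3-methoxy-4-(triisopropylsilyloxy)phenyl]prop-2-enoyl]-1H-benzotriazole | COc1cc(/C=C/C(=O)n2nnc3ccccc32)ccc1O[Si](C(C)C)(C(C)C)C(C)C
F6 | step 2 | (3S,4R)-3,4-epoxy-4-[4-(triisopropylsilyloxy)phenyl]butan-2-one | CC(=O)[C@H]1O[C@@H]1c2ccc(O[Si](C(C)C)(C(C)C)C(C)C)cc2
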